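**Retrosynthetic overview**
1. Target 9 ⇒ dimer 8: cut the C-1′–O bond of the acetate. Forward, this is the last step, an enantioselective allylic C–H acetoxylation of one butyl chain of the C2-symmetric dimer; it also turns the racemic core into separable diastereomers.
2. Dimer 8 ⇒ 2 × furanone 6: head-to-head [2+2] photodimerisation across the two bromomethylidene C=C bonds.
3. Furanone 6 ⇒ keto acid 4: bromination and acid-mediated enol-lactonisation (ring C–O bond).
4. Keto acid 4 ⇒ 1 + 2: acetoacetic ester alkylation and decarboxylation.
Ring order: the two butenolide rings first (as monomer 6), the cyclobutane last.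

Assumption: 8 is carried as the racemate and the core is resolved in step 4 as diastereomers; tert-butyl peracetate, Cu(MeCN)4PF6 and the bisoxazoline ligand are taken as commercial.

**Step 1**
Reactants: 1 ethyl acetoacetate; 2 ethyl 2-bromohexanoate (racemic)
Product: 4 2-butyl-4-oxopentanoic acid (racemic), via diethyl 2-acetyl-3-butylbutanedioate 3 (not isolated)
Conditions: NaOEt (1.05 equiv), EtOH, reflux, 12 h; evaporate; 6 M aq. HCl, reflux, 8 h
Reagents that add atoms: water (O)
Why: Acetoacetic ester synthesis, in which the sodium enolate of 1 displaces bromide from the α-bromo ester (SN2) and acid hydrolysis of both esters is followed by decarboxylation of the β-keto acid; the one stereocentre is racemic and is lost in step 2.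

**Step 2**
Reactants: 4 2-butyl-4-oxopentanoic acid
Product: 6 (5Z)-4-bromo-5-(bromomethylidene)-3-butylfuran-2(5H)-one, via 3,5-dibromo-2-butyl-4-oxopentanoic acid 5 (not isolated)
Conditions: Br2 (2.1 equiv), CHCl3, 0 °C to rt; evaporate; conc. H2SO4, 100 °C, 20 min; ice, extraction, SiO2
Reagents that add atoms: bromine (BrBr)
Why: Acid-catalysed enol bromination of the ketone at C3 and C5, then sulfuric acid-mediated enol-lactonisation (ring C–O bond) with dehydrogenation by the hot acid to the conjugated butenolide, the classical brominated-levulinic-acid route to this furanone class; no stereocentre, and the Z alkene (Br syn to ring O) is the stable isomer.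

**Step 3**
Reactants: 6 (5Z)-4-bromo-5-(bromomethylidene)-3-butylfuran-2(5H)-one (two molecules)
Product: 8 rac-(5S,6S,11R,12R)-4,10,11,12-tetrabromo-3,9-dibutyl-1,7-dioxadispiro[4.0.4.2]dodeca-3,9-diene-2,8-dione, via (5E)-4-bromo-5-(bromomethylidene)-3-butylfuran-2(5H)-one 7 (not isolated)
Conditions: hν (350 nm), 2 M in degassed CH2Cl2, −20 °C, to ca. 60% conversion; SiO2, then crystallisation
Reagents that add atoms: none
Why: [2+2] photodimerisation of a 5-ylidenebutenolide (the protoanemonin-to-anemonin reaction type), in which 6 and 7 interconvert in the light, the bromomethylidene carbons join head to head through the doubly oxygen- and allyl-stabilised 1,4-diradical or excimer, closure with opposed lactone dipoles puts the ring oxygens trans, and 8 (the suprafacial adduct of two E units, with Br trans to Br and each Br trans to the ring O on the neighbouring spiro carbon) is separated from the isomer with Br cis to O and forms as the racemate.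

**Step 4**
Reactants: 8 rac-(5S,6S,11R,12R)-4,10,11,12-tetrabromo-3,9-dibutyl-1,7-dioxadispiro[4.0.4.2]dodeca-3,9-diene-2,8-dione
Product: 9 (1R)-1-[(5S,6S,11R,12R)-4,10,11,12-tetrabromo-9-butyl-2,8-dioxo-1,7-dioxadispiro[4.0.4.2]dodeca-3,9-dien-3-yl]butyl acetate (target)
Conditions: Cu(MeCN)4PF6 (10 mol %), Ph-BOX [2,2′-(propane-2,2-diyl)bis(4-phenyl-4,5-dihydrooxazole), 12 mol %; ligand enantiomer to be chosen for R at C-1′], tBuOOAc (0.8 equiv, syringe pump), MeCN, 0 °C, 48 h, ca. 40% conversion; SiO2, then HPLC; 8 recovered
Reagents that add atoms: tert-butyl peracetate (CC(=O)OOC(C)(C)C)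
Why: Proposed new method: an enantioselective Kharasch–Sosnovsky-type allylic C–H acetoxylation of an acyclic 2-acylallyl methylene with the substrate as limiting reagent, in which monovalent copper cleaves the perester to tBuO• and a bisoxazoline-bound divalent copper acetate, tBuO• abstracts the weakest C–H (C-1′ of a butyl chain, allylic to C3=C4, the site radical bromination attacks in this furanone class), the allyl radical is captured at C-1′ (C4 is fully substituted and flanked by Br and the spiro carbon) with the lactone C=O as a second donor, and C–O reductive elimination from the trivalent copper allyl acetate sets (R) at C-1′ under ligand control, so that the two enantiomers of 8 give two diastereomers and 9 is separated from the one with the mirror-image core; the closest known reaction type is the copper–bisoxazoline asymmetric Kharasch–Sosnovsky oxidation of cycloalkenes, together with copper-catalysed radical-relay C–H functionalisation.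

**Compound list**
1 | ethyl acetoacetate (ethyl 3-oxobutanoate) | CCOC(=O)CC(C)=O | starting material
2 | ethyl 2-bromohexanoate (racemic) | CCCCC(Br)C(=O)OCC | starting material
3 | diethyl 2-acetyl-3-butylbutanedioate (diastereomer mixture) | CCCCC(C(=O)OCC)C(C(C)=O)C(=O)OCC | intermediate
4 | 2-butyl-4-oxopentanoic acid (racemic) | CCCCC(CC(C)=O)C(=O)O | intermediate
5 | 3,5-dibromo-2-butyl-4-oxopentanoic acid (diastereomer mixture) | CCCCC(C(=O)O)C(Br)C(=O)CBr | intermediate
6 | (5Z)-4-bromo-5-(bromomethylidene)-3-butylfuran-2(5H)-one | CCCCC1=C(Br)/C(=C/Br)OC1=O | intermediate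
7 | (5E)-4-bromo-5-(bromomethylidene)-3-butylfuran-2(5H)-one | CCCCC1=C(Br)/C(=C\Br)OC1=O | intermediate
8 | rac-(5S,6S,11R,12R)-4,10,11,12-tetrabromo-3,9-dibutyl-1,7-dioxadispiro[4.0.4.2]dodeca-3,9-diene-2,8-dione (racemate; SMILES shows the enantiomer that leads to 9) | CCCCC1=C(Br)[C@@]2(OC1=O)[C@@H](Br)[C@H](Br)[C@@]21OC(=O)C(CCCC)=C1Br | intermediate
9 | (1R)-1-[(5S,6S,11R,12R)-4,10,11,12-tetrabromo-9-butyl-2,8-dioxo-1,7-dioxadispiro[4.0.4.2]dodeca-3,9-dien-3-yl]butyl acetate | CCCCC1=C(Br)[C@@]2(OC1=O)[C@@H](Br)[C@H](Br)[C@@]21OC(=O)C([C@@H](CCC)OC(C)=O)=C1Br | target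

**Stereocontrol summary**
- The four ring stereocentres (C5, C6, C11, C12) are set relative to one another in step 3.
- Their absolute configuration is selected in step 4 by separating the two C-1′-(R) diastereomers.
- C-1′ (R) is set by the catalyst in step 4; nothing follows that could scramble it.
- The enantiomeric purity of 9 equals the catalyst's selectivity at C-1′, because the (S) acetate of the mirror-image core is the enantiomer of 9.

**Totals**
Total steps: 4. Longest linear sequence: 4 steps (1 + 2 → 4 → 6 → 8 → 9).

**Three steps most likely to fail**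

1. Step 3, the photodimerisation. The head-to-head constitution with trans ring oxygens is well supported by analogy. Which C2-symmetric dibromide dominates is not: a long-lived triplet diradical is expected to close mainly to the isomer with each Br cis to the ring O, because that keeps the ring Br away from the vinylic Br, so 8 may be the minor isomer. The configuration of 8 must be proven by X-ray.
 Fallback, setting out from 6 and returning at 8: replace the solution dimerisation by a lattice-controlled one on the preformed E alkene. 6 is photoisomerised in dilute solution (5 mM, 350 nm), where dimerisation cannot compete, and the E isomer 7 is isolated by chromatography in the dark. 7 is then irradiated as a polycrystalline film at −40 °C. Rotation about the exocyclic bond is frozen there, so addition is suprafacial on both alkenes and the Br-trans-to-O relationship of 7 is carried into 8. This makes no new compound.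

2. Step 4, the proposed new acetoxylation. Risks are low enantioselectivity on an acyclic electron-poor allyl system, hydrogen abstraction at other CH2 groups, double acetoxylation, C–O bond formation at C4, and attack of monovalent copper on the C–Br bonds.
 Fallback with known chemistry, setting out from 8 and returning at 9: NBS and benzoyl peroxide in refluxing PhCF3 brominate one chain at C-1′ (the radical bromination long used on this furanone class), giving 4,10,11,12-tetrabromo-3-(1-bromobutyl)-9-butyl-1,7-dioxadispiro[4.0.4.2]dodeca-3,9-diene-2,8-dione F1 as C-1′ epimers. AgNO3 in aqueous acetone replaces the allylic bromine by hydroxyl to give 4,10,11,12-tetrabromo-9-butyl-3-(1-hydroxybutyl)-1,7-dioxadispiro[4.0.4.2]dodeca-3,9-diene-2,8-dione F2. Vinyl acetate with Candida antarctica lipase B then acetylates only the (R)-carbinols (the furanone is the large group). 9 is separated from its core diastereomer and from the unreacted (S)-alcohols.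

3. Step 2, the bromination and sulfuric acid ring closure. It is harsh, low-yielding, and gives mixtures of brominated furanones.
 Fallback, setting out from 2 and returning at 6: an allenoate bromolactonisation sequence.
 - 2 and PPh3 give (1-ethoxy-1-oxohexan-2-yl)triphenylphosphonium bromide F3, which aqueous NaOH converts into the ylide ethyl 2-(triphenyl-λ5-phosphanylidene)hexanoate F4.
 - F4 with propanoyl chloride and Et3N (ketene Wittig reaction) gives ethyl 2-butylpenta-2,3-dienoate F5.
 - Br2 in CH2Cl2 closes F5 to 4-bromo-3-butyl-5-methylfuran-2(5H)-one F6 with loss of bromoethane.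
 - NBS and benzoyl peroxide brominate C5 to give 4,5-dibromo-3-butyl-5-methylfuran-2(5H)-one F7, and Et3N eliminates HBr to 4-bromo-3-butyl-5-methylidenefuran-2(5H)-one F8.
 - Br2 adds to the exocyclic enol-ester alkene to give 4,5-dibromo-5-(bromomethyl)-3-butylfuran-2(5H)-one F9, and DBU eliminates HBr to 6.

**Further compounds**
F0 | step 3 | none | none
F1 | step 4 | 4,10,11,12-tetrabromo-3-(1-bromobutyl)-9-butyl-1,7-dioxadispiro[4.0.4.2]dodeca-3,9-diene-2,8-dione (C-1′ epimers; core shown as the enantiomer that leads to 9) | CCCCC1=C(Br)[C@@]2(OC1=O)[C@@H](Br)[C@H](Br)[C@@]21OC(=O)C(C(Br)CCC)=C1Br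
F2 | step 4 | 4,10,11,12-tetrabromo-9-butyl-3-(1-hydroxybutyl)-1,7-dioxadispiro[4.0.4.2]dodeca-3,9-diene-2,8-dione (C-1′ epimers; core shown as the enantiomer that leads to 9) | CCCCC1=C(Br)[C@@]2(OC1=O)[C@@H](Br)[C@H](Br)[C@@]21OC(=O)C(C(O)CCC)=C1Br
F3 | step 2 | (1-ethoxy-1-oxohexan-2-yl)triphenylphosphonium bromide | CCCCC(C(=O)OCC)[P+](c1ccccc1)(c1ccccc1)c1ccccc1.[Br-]
F4 | step 2 | ethyl 2-(triphenyl-λ5-phosphanylidene)hexanoate | CCCCC(C(=O)OCC)=P(c1ccccc1)(c1ccccc1)c1ccccc1
F5 | step 2 | ethyl 2-butylpenta-2,3-dienoate (racemic) | CCCCC(=C=CC)C(=O)OCC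
F6 | step 2 | 4-bromo-3-butyl-5-methylfuran-2(5H)-one (racemic) | CCCCC1=C(Br)C(C)OC1=O
F7 | step 2 | 4,5-dibromo-3-butyl-5-methylfuran-2(5H)-one (racemic) | CCCCC1=C(Br)C(C)(Br)OC1=O
F8 | step 2 | 4-bromo-3-butyl-5-methylidenefuran-2(5H)-one | CCCCC1=C(Br)C(=C)OC1=O
F9 | step 2 | 4,5-dibromo-5-(bromomethyl)-3-butylfuran-2(5H)-one (racemic) | CCCCC1=C(Br)C(Br)(CBr)OC1=O
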